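**Retrosynthetic overview**
1. The C1–O ester bond is made last-but-one by a rhodium-catalysed allylic C–H acyloxylation of the trans-fused alcohol 23 with 3-acetoxy-4-methoxybenzoic acid 30 (built from catechol), followed by deacetylation.
2. The six-membered ring is formed last, by ring-closing metathesis of diene 22, which comes from double methylenation of keto-lactol 21.
3. The C11 carbinol is set by closing a bridged γ-lactone (19) from cycloheptene acid 18; the seven-membered ring is formed first, by ring-closing metathesis of acid 17.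
4. The C3–C4 bond and both ring-fusion stereocentres come from an Ireland–Claisen rearrangement of ester 14, with chirality transfer from the (R)-allylic alcohol 8 (CBS reduction).
5. Ester 14 is joined from acid 13 (methyl 3-methylbut-2-enoate + butenyl Grignard) and alcohol 8 (hex-5-en-2-one + 3-bromobutan-2-one).

Assumption: terpene carbons are labelled C1 (ester carbinol carbon), C2 (ring CH2), C3/C4 (ring-fusion carbons; C3 next to carbinol carbon C11, C4 next to the CMe2 carbon C7), C5=C6 (alkene, methyl on C6), C8–C10 (CH2 groups of the seven-membered ring); but-3-en-1-ylmagnesium bromide is bought as a THF solution.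

**Fragment A: allylic alcohol 8**

Step 1
Reactants: 1 hex-5-en-2-one
Product: 2 2-(but-3-en-1-yl)-2-methyl-1,3-dioxolane
Conditions: HOCH2CH2OH, p-TsOH (cat.), benzene, reflux, Dean–Stark
Reagents that add atoms: ethane-1,2-diol OCCO
Why: Acid-catalysed ketalisation with azeotropic water removal masks the ketone against the later enolate, hydride and ylide steps.

Step 2
Reactants: 2 2-(but-3-en-1-yl)-2-methyl-1,3-dioxolane
Product: 3 3-(2-methyl-1,3-dioxolan-2-yl)propanal
Conditions: O3, CH2Cl2, −78 °C; PPh3, −78 °C to rt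
Reagents that add atoms: ozone [O-][O+]=O
Why: Ozonolysis of the terminal alkene with reductive work-up gives the aldehyde while the dioxolane is inert.

Step 3
Reactants: 4 3-bromobutan-2-one
Product: 6 3-(triphenylphosphoranylidene)butan-2-one, via phosphonium bromide 5 (not isolated)
Conditions: PPh3, toluene, 60 °C; then aq. NaOH, CH2Cl2, rt
Reagents that add atoms: triphenylphosphine c1ccc(cc1)P(c1ccccc1)c1ccccc1
Why: SN2 displacement of the α-bromide by the phosphine and deprotonation of the acidic α-CH give the stabilised ylide.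

Step 4
Reactants: 3 3-(2-methyl-1,3-dioxolan-2-yl)propanal; 6 3-(triphenylphosphoranylidene)butan-2-one
Product: 7 (E)-3-methyl-6-(2-methyl-1,3-dioxolan-2-yl)hex-3-en-2-one
Conditions: toluene, 90 °C
Reagents that add atoms: none
Why: Wittig olefination with an α-branched stabilised ylide gives the (E)-trisubstituted enone under thermodynamic control.

Step 5
Reactants: 7 (E)-3-methyl-6-(2-methyl-1,3-dioxolan-2-yl)hex-3-en-2-one
Product: 8 (2R,3E)-3-methyl-6-(2-methyl-1,3-dioxolan-2-yl)hex-3-en-2-ol
Conditions: (S)-2-methyl-CBS-oxazaborolidine (10 mol%), BH3·SMe2, THF, −30 °C; aq. work-up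
Reagents that add atoms: none
Why: Corey–Bakshi–Shibata reduction, in which the alkenyl group acts as the large substituent so that the (S)-catalyst delivers hydride to give the (R)-carbinol, the stereocentre from which C3 and C4 are later derived.

**Fragment B: acid 13**

Step 6
Reactants: 9 methyl 3-methylbut-2-enoate; 10 but-3-en-1-ylmagnesium bromide
Product: 12 methyl 3,3-dimethylhept-6-enoate, via ketene silyl acetal 11 (not isolated)
Conditions: CuI (10 mol%), Me3SiCl (2 equiv), THF, −40 to 0 °C; then 1 M HCl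
Reagents that add atoms: none
Why: Copper-catalysed, Me3SiCl-accelerated conjugate addition of the Grignard reagent to the β,β-disubstituted enoate builds the quaternary carbon C7, and the silyl ketene acetal is hydrolysed on work-up.

Step 7
Reactants: 12 methyl 3,3-dimethylhept-6-enoate
Product: 13 3,3-dimethylhept-6-enoic acid
Conditions: LiOH, THF/H2O, 50 °C; then 1 M HCl
Reagents that add atoms: lithium hydroxide [Li+].[OH-]
Why: Simple saponification of an unhindered methyl ester.

**Union and core**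

Step 8
Reactants: 13 3,3-dimethylhept-6-enoic acid; 8 (2R,3E)-3-methyl-6-(2-methyl-1,3-dioxolan-2-yl)hex-3-en-2-ol
Product: 14 (2R,3E)-3-methyl-6-(2-methyl-1,3-dioxolan-2-yl)hex-3-en-2-yl 3,3-dimethylhept-6-enoate
Conditions: DCC, DMAP (cat.), CH2Cl2, 0 °C to rt
Reagents that add atoms: none
Why: Steglich esterification joins the two fragments without touching the carbinol stereocentre.

Step 9
Reactants: 14 (2R,3E)-3-methyl-6-(2-methyl-1,3-dioxolan-2-yl)hex-3-en-2-yl 3,3-dimethylhept-6-enoate
Product: 17 (2R,3R,4E)-4-methyl-2-(2-methylhex-5-en-2-yl)-3-[2-(2-methyl-1,3-dioxolan-2-yl)ethyl]hex-4-enoic acid, via ketene silyl acetal 15 (not isolated), via trimethylsilyl ester 16 (not isolated)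
Conditions: LiN(i-Pr)2, THF, −78 °C; Me3SiCl, Et3N, −78 to 50 °C; then aq. NaOH, citric acid to pH 4
Reagents that add atoms: none
Why: Ireland–Claisen rearrangement, in which kinetic enolisation in THF places the tert-alkyl group cis to the allyl oxygen and the chair transition state with the carbinol methyl equatorial forms the C3–C4 bond and transfers the (R)-carbinol chirality to C3 and C4 (the relationship that becomes the trans ring fusion).

Step 10
Reactants: 17 (2R,3R,4E)-4-methyl-2-(2-methylhex-5-en-2-yl)-3-[2-(2-methyl-1,3-dioxolan-2-yl)ethyl]hex-4-enoic acid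
Product: 18 (1R,2R)-3,7,7-trimethyl-2-[2-(2-methyl-1,3-dioxolan-2-yl)ethyl]cyclohept-3-ene-1-carboxylic acid
Conditions: second-generation Grubbs catalyst (5 mol%), toluene (5 mM), 80 °C
Reagents that add atoms: none
Why: Ring-closing metathesis between the terminal vinyl group and the trisubstituted alkene, helped by the gem-dimethyl group, closes the seven-membered ring with the C10=C11 alkene and releases propene.

Step 11
Reactants: 18 (1R,2R)-3,7,7-trimethyl-2-[2-(2-methyl-1,3-dioxolan-2-yl)ethyl]cyclohept-3-ene-1-carboxylic acid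
Product: 19 (1R,6R,9R)-2,2,6-trimethyl-9-[2-(2-methyl-1,3-dioxolan-2-yl)ethyl]-7-oxabicyclo[4.2.1]nonan-8-one
Conditions: Co(3,5-tBu2-salen) [C32H46CoN2O2] (3 mol%), N-fluoro-2,4,6-trimethylpyridinium tetrafluoroborate (1.5 equiv), (Me2SiH)2O (1.5 equiv), PhCF3, 0 °C to rt; aq. NaHCO3
Reagents that add atoms: none
Why: Cobalt-hydride hydrogen-atom-transfer hydroacyloxylation (Mukaiyama-type radical–polar crossover) puts H on C10 and lets the carboxyl capture the tertiary C11 centre, which is only possible on the face carrying C4–CO2H, so C11–O is set cis to C5 and to C3–H as in the target.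

Step 12
Reactants: 19 (1R,6R,9R)-2,2,6-trimethyl-9-[2-(2-methyl-1,3-dioxolan-2-yl)ethyl]-7-oxabicyclo[4.2.1]nonan-8-one
Product: 20 (1R,6R,9R)-2,2,6-trimethyl-9-[2-(2-methyl-1,3-dioxolan-2-yl)ethyl]-7-oxabicyclo[4.2.1]nonan-8-ol (anomer mixture)
Conditions: i-Bu2AlH (1.1 equiv), CH2Cl2, −78 °C; aq. work-up
Reagents that add atoms: none
Why: Partial reduction of the γ-lactone stops at the lactol at −78 °C and leaves the ketal untouched.

Step 13
Reactants: 20 (1R,6R,9R)-2,2,6-trimethyl-9-[2-(2-methyl-1,3-dioxolan-2-yl)ethyl]-7-oxabicyclo[4.2.1]nonan-8-ol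
Product: 21 4-[(1R,6R,9R)-8-hydroxy-2,2,6-trimethyl-7-oxabicyclo[4.2.1]nonan-9-yl]butan-2-one
Conditions: PPTS (cat.), acetone/H2O (4:1), 45 °C
Reagents that add atoms: water O
Why: Mild acid hydrolysis removes the dioxolane while the bridged lactol, which fixes the C4 configuration, is unchanged.

Step 14
Reactants: 21 4-[(1R,6R,9R)-8-hydroxy-2,2,6-trimethyl-7-oxabicyclo[4.2.1]nonan-9-yl]butan-2-one
Product: 22 (1R,2R,3R)-3-ethenyl-1,4,4-trimethyl-2-(3-methylbut-3-en-1-yl)cycloheptan-1-ol
Conditions: Ph3PCH3Br (6 equiv), KOt-Bu (5.5 equiv), THF, 0 to 50 °C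
Reagents that add atoms: methyltriphenylphosphonium bromide C[P+](c1ccccc1)(c1ccccc1)c1ccccc1.[Br-]
Why: Double Wittig methylenation converts the methyl ketone into the isopropenyl group and the lactol, through its open hydroxy-aldehyde form, into the vinyl group, which frees the tertiary C11–OH.

Step 15
Reactants: 22 (1R,2R,3R)-3-ethenyl-1,4,4-trimethyl-2-(3-methylbut-3-en-1-yl)cycloheptan-1-ol
Product: 23 (4aR,5R,9aR)-2,5,9,9-tetramethyl-4,4a,5,6,7,8,9,9a-octahydro-3H-benzo[7]annulen-5-ol (trans ring fusion, OH cis to C3–H)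
Conditions: second-generation Grubbs catalyst (5 mol%), CH2Cl2, 40 °C
Reagents that add atoms: none
Why: Ring-closing metathesis of the vinyl and isopropenyl groups held trans on C4 and C3 closes the trans-fused cyclohexene with the trisubstituted C5=C6 alkene and releases ethene.

**Fragment C: acid 30**

Step 16
Reactants: 24 benzene-1,2-diol (catechol)
Product: 25 2-methoxyphenol
Conditions: MeI (1.0 equiv), K2CO3, acetone, reflux
Reagents that add atoms: iodomethane CI
Why: Williamson mono-methylation with one equivalent of MeI, the dimethyl ether being removed by base extraction.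

Step 17
Reactants: 25 2-methoxyphenol
Product: 26 2-methoxyphenyl acetate
Conditions: Ac2O, pyridine, DMAP (cat.), rt
Reagents that add atoms: acetic anhydride CC(=O)OC(C)=O
Why: Acetylation makes this oxygen the weaker donor so that the methoxy group directs the next substitution.

Step 18
Reactants: 26 2-methoxyphenyl acetate
Product: 27 5-bromo-2-methoxyphenyl acetate
Conditions: N-bromosuccinimide, MeCN, rt
Reagents that add atoms: N-bromosuccinimide O=C1CCC(=O)N1Br
Why: Electrophilic aromatic bromination occurs para to the stronger methoxy donor.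

Step 19
Reactants: 27 5-bromo-2-methoxyphenyl acetate
Product: 29 3-hydroxy-4-methoxybenzoic acid, via 5-bromo-2-methoxyphenol 28 (not isolated)
Conditions: Pd(OAc)2 (2 mol%), Xantphos (4 mol%), CO (1 atm), K2CO3 (4 equiv), dioxane/H2O, 100 °C; then 2 M HCl
Reagents that add atoms: carbon monoxide [C-]#[O+]; water O
Why: The aryl acetate is saponified in the basic medium and the aryl bromide then undergoes palladium-catalysed hydroxycarbonylation (oxidative addition to zerovalent palladium, CO insertion, hydrolysis of the acyl complex).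

Step 20
Reactants: 29 3-hydroxy-4-methoxybenzoic acid
Product: 30 3-acetoxy-4-methoxybenzoic acid
Conditions: Ac2O, 2 M NaOH, 0 °C; then 2 M HCl
Reagents that add atoms: acetic anhydride CC(=O)OC(C)=O
Why: Schotten–Baumann acetylation caps the phenol, which would otherwise compete as a nucleophile in the coupling, and leaves the carboxylic acid free.

**Coupling and end game**

Step 21
Reactants: 23 (4aR,5R,9aR)-2,5,9,9-tetramethyl-4,4a,5,6,7,8,9,9a-octahydro-3H-benzo[7]annulen-5-ol; 30 3-acetoxy-4-methoxybenzoic acid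
Product: 31 (3R,4aR,5R,9aR)-5-hydroxy-2,5,9,9-tetramethyl-4,4a,5,6,7,8,9,9a-octahydro-3H-benzo[7]annulen-3-yl 3-acetoxy-4-methoxybenzoate
Conditions: [Cp*Rh(MeCN)3](SbF6)2 (5 mol%), Ag2CO3 (1.2 equiv), 30 (1.3 equiv), 4 Å sieves, PhCF3, 40 °C
Reagents that add atoms: none
Why: Proposed new method: a hydroxyl-assisted, stereoretentive allylic C–H acyloxylation of a trisubstituted cycloalkene with about one equivalent of an arenecarboxylic acid, in which cationic trivalent rhodium binds the C5=C6 alkene on the face of the C11–OH (a possible second donor), its carboxylate ligand removes the pseudoaxial C1–H on that face by concerted metalation–deprotonation (the tertiary C4–H is on the other face and shielded by the quaternary C7) to give the endocyclic C1–C6–C5 allyl, and oxidation by Ag2CO3 to tetravalent rhodium triggers inner-sphere C–O reductive elimination at the less hindered terminus C1 on the metal-bearing face, so the ester replaces the pseudoaxial hydrogen and C1 is set cis to C3–H and C11–OH; the closest known reactions are Cp*Rh-catalysed allylic C–H amination and etherification of internal olefins through rhodium allyl intermediates and Pd/sulfoxide-catalysed allylic C–H esterification of terminal olefins with carboxylic acids.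

Step 22
Reactants: 31 (3R,4aR,5R,9aR)-5-hydroxy-2,5,9,9-tetramethyl-4,4a,5,6,7,8,9,9a-octahydro-3H-benzo[7]annulen-3-yl 3-acetoxy-4-methoxybenzoate
Product: 32 (3R,4aR,5R,9aR)-5-hydroxy-2,5,9,9-tetramethyl-4,4a,5,6,7,8,9,9a-octahydro-3H-benzo[7]annulen-3-yl 3-hydroxy-4-methoxybenzoate (CNP0210711.2)
Conditions: K2CO3 (0.2 equiv), MeOH, 0 °C
Reagents that add atoms: none
Why: Mild methanolysis cleaves the aryl acetate (phenoxide leaving group) much faster than the hindered secondary allylic benzoate and touches no stereocentre.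

**Compound list**
1 | hex-5-en-2-one | CC(=O)CCC=C | starting material
2 | 2-(but-3-en-1-yl)-2-methyl-1,3-dioxolane | C=CCCC1(C)OCCO1 | intermediate
3 | 3-(2-methyl-1,3-dioxolan-2-yl)propanal | O=CCCC1(C)OCCO1 | intermediate
4 | 3-bromobutan-2-one | CC(=O)C(C)Br | starting material
5 | (3-oxobutan-2-yl)triphenylphosphonium bromide | CC(=O)C(C)[P+](c1ccccc1)(c1ccccc1)c1ccccc1.[Br-] | intermediate
6 | 3-(triphenylphosphoranylidene)butan-2-one | CC(=O)C(C)=P(c1ccccc1)(c1ccccc1)c1ccccc1 | intermediate
7 | (E)-3-methyl-6-(2-methyl-1,3-dioxolan-2-yl)hex-3-en-2-one | CC(=O)/C(C)=C/CCC1(C)OCCO1 | intermediate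
8 | (2R,3E)-3-methyl-6-(2-methyl-1,3-dioxolan-2-yl)hex-3-en-2-ol | C[C@@H](O)/C(C)=C/CCC1(C)OCCO1 | intermediate
9 | methyl 3-methylbut-2-enoate | COC(=O)C=C(C)C | starting material
10 | but-3-en-1-ylmagnesium bromide | C=CCC[Mg]Br | starting material
11 | ketene silyl acetal of 12 (1-methoxy-3,3-dimethyl-1-trimethylsilyloxyhepta-1,6-diene) | C=CCCC(C)(C)C=C(OC)O[Si](C)(C)C | intermediate
12 | methyl 3,3-dimethylhept-6-enoate | C=CCCC(C)(C)CC(=O)OC | intermediate
13 | 3,3-dimethylhept-6-enoic acid | C=CCCC(C)(C)CC(=O)O | intermediate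
14 | (2R,3E)-3-methyl-6-(2-methyl-1,3-dioxolan-2-yl)hex-3-en-2-yl 3,3-dimethylhept-6-enoate | C=CCCC(C)(C)CC(=O)O[C@H](C)/C(C)=C/CCC1(C)OCCO1 | intermediate
15 | ketene silyl acetal of 14 (tert-alkyl group trans to OSiMe3, cis to the allyl oxygen) | C=CCCC(C)(C)/C=C(/O[Si](C)(C)C)O[C@H](C)/C(C)=C/CCC1(C)OCCO1 | intermediate
16 | trimethylsilyl ester of acid 17 | CC1(CC[C@@H](/C(C)=C/C)[C@@H](C(=O)O[Si](C)(C)C)C(C)(C)CCC=C)OCCO1 | intermediate
17 | (2R,3R,4E)-4-methyl-2-(2-methylhex-5-en-2-yl)-3-[2-(2-methyl-1,3-dioxolan-2-yl)ethyl]hex-4-enoic acid | CC1(CC[C@@H](/C(C)=C/C)[C@@H](C(=O)O)C(C)(C)CCC=C)OCCO1 | intermediate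
18 | (1R,2R)-3,7,7-trimethyl-2-[2-(2-methyl-1,3-dioxolan-2-yl)ethyl]cyclohept-3-ene-1-carboxylic acid (CO2H and side chain trans) | CC1(CC[C@@H]2[C@@H](C(=O)O)C(C)(C)CCC=C2C)OCCO1 | intermediate
19 | (1R,6R,9R)-2,2,6-trimethyl-9-[2-(2-methyl-1,3-dioxolan-2-yl)ethyl]-7-oxabicyclo[4.2.1]nonan-8-one | CC1(CC[C@@H]2[C@H]3C(=O)O[C@]2(C)CCCC3(C)C)OCCO1 | intermediate
20 | (1R,6R,9R)-2,2,6-trimethyl-9-[2-(2-methyl-1,3-dioxolan-2-yl)ethyl]-7-oxabicyclo[4.2.1]nonan-8-ol (anomer mixture) | CC1(CC[C@@H]2[C@H]3C(O)O[C@]2(C)CCCC3(C)C)OCCO1 | intermediate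
21 | 4-[(1R,6R,9R)-8-hydroxy-2,2,6-trimethyl-7-oxabicyclo[4.2.1]nonan-9-yl]butan-2-one (anomer mixture) | CC(=O)CC[C@@H]1[C@H]2C(O)O[C@]1(C)CCCC2(C)C | intermediate
22 | (1R,2R,3R)-3-ethenyl-1,4,4-trimethyl-2-(3-methylbut-3-en-1-yl)cycloheptan-1-ol | C=C(C)CC[C@@H]1[C@@H](C=C)C(C)(C)CCC[C@@]1(C)O | intermediate
23 | (4aR,5R,9aR)-2,5,9,9-tetramethyl-4,4a,5,6,7,8,9,9a-octahydro-3H-benzo[7]annulen-5-ol (trans-fused; OH cis to the adjacent ring-fusion H) | C1C[C@@H]2[C@@H](C=C1C)C(C)(C)CCC[C@@]2(C)O | intermediate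
24 | benzene-1,2-diol (catechol) | Oc1ccccc1O | starting material
25 | 2-methoxyphenol | COc1ccccc1O | intermediate
26 | 2-methoxyphenyl acetate | COc1ccccc1OC(C)=O | intermediate
27 | 5-bromo-2-methoxyphenyl acetate | COc1ccc(Br)cc1OC(C)=O | intermediate
28 | 5-bromo-2-methoxyphenol | COc1ccc(Br)cc1O | intermediate
29 | 3-hydroxy-4-methoxybenzoic acid | COc1ccc(C(=O)O)cc1O | intermediate
30 | 3-acetoxy-4-methoxybenzoic acid | COc1ccc(C(=O)O)cc1OC(C)=O | intermediate
31 | (3R,4aR,5R,9aR)-5-hydroxy-2,5,9,9-tetramethyl-4,4a,5,6,7,8,9,9a-octahydro-3H-benzo[7]annulen-3-yl 3-acetoxy-4-methoxybenzoate | COc1ccc(C(=O)O[C@@H]2C[C@@H]3[C@@H](C=C2C)C(C)(C)CCC[C@@]3(C)O)cc1OC(C)=O | intermediate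
32 | (3R,4aR,5R,9aR)-5-hydroxy-2,5,9,9-tetramethyl-4,4a,5,6,7,8,9,9a-octahydro-3H-benzo[7]annulen-3-yl 3-hydroxy-4-methoxybenzoate | COc1ccc(C(=O)O[C@@H]2C[C@@H]3[C@@H](C=C2C)C(C)(C)CCC[C@@]3(C)O)cc1O | target

**Step count and risks**

Total step count: 22. Longest linear sequence: 14 steps (steps 1, 2, 4, 5, 8 to 15, 21, 22).

Step 21 (the proposed rhodium-catalysed C–H acyloxylation) is the most likely to fail. Activation of the C6 methyl group, C–O formation at C5, or Lewis-acid ionisation of the tertiary alcohol or of the allylic ester could compete. The fallback uses known chemistry and sets out from 23. SeO2 (0.5 equiv) with t-BuOOH in CH2Cl2 at 0 °C to rt oxidises the ring CH2 next to the methyl-bearing alkene carbon by ene reaction and [2,3]-shift, which replaces the pseudoaxial hydrogen. This gives the allylic alcohol (3R,4aR,5R,9aR)-2,5,9,9-tetramethyl-4,4a,5,6,7,8,9,9a-octahydro-3H-benzo[7]annulene-3,5-diol F1. Acylation of its secondary hydroxyl with acid 30 (EDC·HCl, DMAP, CH2Cl2) then gives 31, where the route is rejoined.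

Step 11 (cobalt-hydride hydroacyloxylation to a bridged lactone) may suffer from olefin isomerisation or slow capture at the hindered tertiary centre. The fallback sets out from 18. Iodolactonisation (I2, NaHCO3, MeCN/H2O, 0 °C) gives by anti addition the iodolactone (1R,5S,6S,9R)-5-iodo-2,2,6-trimethyl-9-[2-(2-methyl-1,3-dioxolan-2-yl)ethyl]-7-oxabicyclo[4.2.1]nonan-8-one F2, again with C11–O necessarily cis to C5. Radical deiodination (Bu3SnH, AIBN, benzene, 80 °C) returns to the route at 19.

Step 10 (ring-closing metathesis onto a trisubstituted alkene next to a stereocentre) may be slow or give dimers. The fallback sets out from 17 and closes the same ring by carbonyl coupling: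
- Me3SiCHN2 in MeOH/toluene gives the methyl ester F3.
- Ozonolysis (O3, CH2Cl2, −78 °C; Me2S) cleaves both alkenes to the keto aldehyde F4.
- McMurry coupling with low-valent titanium (TiCl3, Zn(Cu), DME, reflux, high dilution) forms the C10=C11 bond and gives the cycloheptene ester F5.
- LiOH in THF/H2O returns to the route at 18.

Further compounds
F1 | step 21 | (3R,4aR,5R,9aR)-2,5,9,9-tetramethyl-4,4a,5,6,7,8,9,9a-octahydro-3H-benzo[7]annulene-3,5-diol | O[C@@H]1C[C@@H]2[C@@H](C=C1C)C(C)(C)CCC[C@@]2(C)O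
F2 | step 11 | (1R,5S,6S,9R)-5-iodo-2,2,6-trimethyl-9-[2-(2-methyl-1,3-dioxolan-2-yl)ethyl]-7-oxabicyclo[4.2.1]nonan-8-one (I trans to the lactone oxygen) | CC1(CC[C@@H]2[C@H]3C(=O)O[C@]2(C)[C@@H](I)CCC3(C)C)OCCO1
F3 | step 10 | methyl (2R,3R,4E)-4-methyl-2-(2-methylhex-5-en-2-yl)-3-[2-(2-methyl-1,3-dioxolan-2-yl)ethyl]hex-4-enoate | CC1(CC[C@@H](/C(C)=C/C)[C@@H](C(=O)OC)C(C)(C)CCC=C)OCCO1
F4 | step 10 | methyl (2R,3R)-3-acetyl-2-(2-methyl-5-oxopentan-2-yl)-5-(2-methyl-1,3-dioxolan-2-yl)pentanoate | CC1(CC[C@@H](C(C)=O)[C@@H](C(=O)OC)C(C)(C)CCC=O)OCCO1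
F5 | step 10 | methyl (1R,2R)-3,7,7-trimethyl-2-[2-(2-methyl-1,3-dioxolan-2-yl)ethyl]cyclohept-3-ene-1-carboxylate | CC1(CC[C@@H]2[C@@H](C(=O)OC)C(C)(C)CCC=C2C)OCCO1
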